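The clock runs for 1.0 min at one constant temperature, in two flasks that differ in their charge of incoming ligand.

    starting complex + incoming ligand → leaving ligand + complex with one exchanged (k1 = 34.7 M⁻¹ s⁻¹)
    complex with one exchanged + incoming ligand → leaving ligand + complex with two exchanged (k2 = 75.4 M⁻¹ s⁻¹)
    starting complex → decomposition product (k3 = 2.69 × 10⁻⁴ s⁻¹)

| setting | elm | birch |
|---|---|---|
| starting complex | 10 mM | 10 mM |
| incoming ligand | 0.900 equiv | 1.20 equiv |
| time | 1.0 min | 1.0 min |

1. which of these there is most of at the end, counted by the starting complex in it, elm (complex with two exchanged / complex with one exchanged / starting complex)
2. which of these there is most of at the end, counted by the starting complex in it, birch (complex with two exchanged / complex with one exchanged / starting complex)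
3. how much there is at the end of the one of these that leads, in percent of the starting complex charged: elm
4. how much there is at the end of the one of these that leads, in percent of the starting complex charged: birch

*Does the minute matter?* Not much. At elm's charges step 1 alone halves the starting complex in 2.2 s, short against 1.0 min, while step 3 alone needs 43 min. So I assume that the incoming ligand, the limiting reagent, is consumed, and I ask how it divides.

*How, without [incoming ligand] against time?* Both exchanges run at the same [incoming ligand], so dividing one rate by the other removes it, and time with it. What remains is S = 2.17, the rate constant of the second exchange over that of the first, the selectivity factor. Let s be [starting complex] over its charge. Integrating gives the fraction a in complex with one exchanged: a = (s − s^S)/(S − 1).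

*But you don't have s.* The balance gives it. Complex with one exchanged took one incoming ligand and complex with two exchanged took two, so, with the decomposition product set aside for now, s = 1 − (equiv + a)/2. I start from a = 0 and repeat. Elm walks 55.0%, 43.2%, 43.5%. Birch walks 40.0%, 28.8%, 30.6%, 30.2%.

*And step 3?* In elm I charge it the full minute at that level, which I put at 0.702% of the starting complex. So I reckon elm at 42.8% starting complex, more than its 33.4% complex with two exchanged. For birch, with step 3 left out, I reckon 50.4% complex with two exchanged, more than its 30.2% starting complex.

The forecast names starting complex at 42.7% (41.5% to 44%) for elm and complex with two exchanged at 50.3% (49% to 51.5%) for birch, against my 42.8% and 50.4%, holding that “each outcome is set by stoichiometry and the selectivity”.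

The simulation gives starting complex at 42.7% for elm and complex with two exchanged at 50.3% for birch.

At elm's charges step 2 alone halves the complex with one exchanged in 1.0 s, faster than the 2.2 s in which step 1 alone halves the starting complex, by the factor S = 2.17, and in elm that S applied to starting complex plus decomposition product, 43.5%, gives 23.1% complex with one exchanged, where the flask holds 23.1%. In the flask like birch but charged with 0.300 equiv of incoming ligand, the same S applied to 76.1% gives 17.8%, and that flask holds 17.8% complex with one exchanged.

The numbers of this flask are those of an exercise; the result is computed.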